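**Plan**

Ring letters: A is the benzo ring of the chromanone, C its pyranone ring, B the 2-phenyl group, D the 2,6-dihydroxy-4-methoxy-3-methylphenyl ring.
- Enabling feature: the methine carbon carries three aryl groups (C8 of ring A, C1 of ring D, phenyl) and sits ortho to a phenolic oxygen of ring D. It can therefore begin as a formyl carbon on C8, take C1 of ring D by boron-templated ortho attack, and then receive phenyl from that same boron through the ring D ortho-quinone methide.
- Retrosynthetic cuts, in order: the ring D O–CH3 and the two ring A O-benzyl groups; then methine–C1(ring D) and methine–phenyl together; then C8–CHO, C2–phenyl and C6–CH3.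
- Forward: rings A and C come intact from 5,7-dihydroxychromone. The sequence is O7 benzylation, C6 iodination and methylation, O5 benzylation, phenyl to C2, formyl to C8, the three-component union, O-methylation on ring D and hydrogenolysis. No ring is built except a temporary dioxaborin.
- Stereochemistry: C2 (S) comes from a rhodium-catalysed asymmetric 1,4-addition under a chiral bisphosphine; the methine (S) comes from the chiral biphenol bound to boron during phenyl transfer.

Key step: step 7

Assumption: the (S) antipode written for MeO-F12-BIPHEP (step 5) is taken to give the (2S) centre; if the sense of induction is the opposite, the antipodal ligand is used. For 3,3'-dibromo-BINOL (step 7), the antipode that gives the (S)-methine centre is meant.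

**Route**

Step 1
Reactants: 1 5,7-dihydroxy-4H-chromen-4-one
Product: 2 7-(benzyloxy)-5-hydroxy-4H-chromen-4-one
Conditions: BnBr (1.05 equiv), K2CO3, acetone, reflux
Reagents that add atoms: benzyl bromide, BrCc1ccccc1
Why: Williamson etherification should be selective for O7 because the 5-hydroxyl is held in a hydrogen bond to the C4 carbonyl and is much less acidic and nucleophilic.

Step 2
Reactants: 2 7-(benzyloxy)-5-hydroxy-4H-chromen-4-one
Product: 3 7-(benzyloxy)-5-hydroxy-6-iodo-4H-chromen-4-one
Conditions: NIS (1.05 equiv), DMF, rt, dark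
Reagents that add atoms: N-iodosuccinimide, O=C1CCC(=O)N1I
Why: Electrophilic aromatic iodination of a 5-hydroxy-7-alkoxy chromone or flavone is directed by the free chelated 5-hydroxyl to its ortho carbon C6 rather than to C8 or the electron-poor C3.

Step 3
Reactants: 3 7-(benzyloxy)-5-hydroxy-6-iodo-4H-chromen-4-one
Product: 4 7-(benzyloxy)-5-hydroxy-6-methyl-4H-chromen-4-one
Conditions: (MeBO)3, Pd(PPh3)4 (10 mol %), K2CO3, 1,4-dioxane, 100 °C
Reagents that add atoms: trimethylboroxine, CB1OB(C)OB(C)O1
Why: Suzuki–Miyaura methylation should work because oxidative addition into the aryl iodide and transfer of the small methyl group tolerate the two ortho substituents and the free phenol.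

Step 4
Reactants: 4 7-(benzyloxy)-5-hydroxy-6-methyl-4H-chromen-4-one
Product: 5 5,7-bis(benzyloxy)-6-methyl-4H-chromen-4-one
Conditions: BnBr (1.5 equiv), K2CO3, nBu4NI (cat.), DMF, 70 °C
Reagents that add atoms: benzyl bromide, BrCc1ccccc1
Why: Williamson etherification of the chelated, hindered 5-hydroxyl, now the only acidic site, should proceed under these more forcing conditions.

Step 5
Reactants: 5 5,7-bis(benzyloxy)-6-methyl-4H-chromen-4-one; 6 phenylboronic acid
Product: 7 (2S)-5,7-bis(benzyloxy)-6-methyl-2-phenylchroman-4-one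
Conditions: 6 (3 equiv), [RhOH(cod)]2 (1.5 mol %), (S)-MeO-F12-BIPHEP (3.3 mol %), PhMe–H2O, 25 °C
Reagents that add atoms: none
Why: Rhodium-catalysed asymmetric 1,4-addition of an arylboronic acid to a chromone (Hayashi–Miyaura type) is precedented for 5,7-dioxygenated chromones; the phenylrhodium species bearing the electron-poor atropisomeric bisphosphine inserts the C2=C3 bond from one face and sets C2 as (S), and the base-free conditions at room temperature avoid opening of ring C.

Step 6
Reactants: 7 (2S)-5,7-bis(benzyloxy)-6-methyl-2-phenylchroman-4-one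
Product: 9 (2S)-5,7-bis(benzyloxy)-6-methyl-4-oxo-2-phenylchromane-8-carbaldehyde, via chloro(methoxy)methyl ether 8 (not isolated)
Conditions: Cl2CHOMe (2 equiv), AgOTf (2.2 equiv), CH2Cl2, −78 °C; aq. NaHCO3
Reagents that add atoms: dichloromethyl methyl ether, COC(Cl)Cl; water, O
Why: Rieche formylation (Friedel–Crafts attack on the methoxychlorocarbenium ion, then hydrolysis of chloro ether 8 on work-up) should occur at C8, the only free position of ring A, which is activated by O1 and the 7-benzyloxy group ortho and the 5-benzyloxy group para; the silver-promoted variant runs at −78 °C, which should spare the benzyl ethers and the C2 stereocentre.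

Step 7
Reactants: 9 (2S)-5,7-bis(benzyloxy)-6-methyl-4-oxo-2-phenylchromane-8-carbaldehyde; 10 2-methylbenzene-1,3,5-triol (2-methylphloroglucinol); 6 phenylboronic acid
Product: 13 (2S)-5,7-bis(benzyloxy)-6-methyl-2-phenyl-8-[(S)-phenyl(2,4,6-trihydroxy-3-methylphenyl)methyl]chroman-4-one, via 2-phenyl-1,3,2-benzodioxaborin 11 (not isolated), via quinone methide boron ate complex 12 (not isolated)
Conditions: 10 (1.5 equiv) and 6 (3 equiv) premixed, then 9, EtCO2H (20 mol %), 4 Å MS, PhMe, 50 °C; then 3,3'-Br2-BINOL (20 mol %, enantiomer chosen for the (S)-methine), 25–40 °C; aq. NH4Cl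
Reagents that add atoms: none
Why: Proposed new method: phenylboronic acid 6 esterifies a hydroxyl of 10 and binds the aldehyde oxygen of 9, so the carbon ortho to the boron-bound oxygen attacks the carbonyl within a six-membered chelate (forming methine–C1 of ring D), and the temporary six-membered 1,3,2-dioxaborin ring of 11 closes by B–O bond formation to the new carbinol oxygen; this is the only ring formed and it does not survive. The dibromobiphenol then displaces the benzylic oxygen from boron and, helped by the two electron-rich aryl groups, the C–O bond ionises to the ring D ortho-quinone methide held on boron as ate complex 12, from which phenyl migrates through a six-membered transition state from boron to the exocyclic carbon (forming methine–phenyl). The closest known reaction types are the arylboronic acid-templated ortho-hydroxyalkylation of phenols with aldehydes (Nagata reaction) and the chiral biphenol-catalysed addition of aryl and alkenyl boronates to ortho-quinone methides, including variants in which the quinone methide is made in situ from a simple phenol and an aldehyde; what has not been combined in one operation is a phloroglucinol, a free arylboronic acid serving as both template and aryl donor, and a triarylmethane product. The methine stereocentre is set by the axially chiral biphenolate on boron, which should shield one face of the quinone methide whose exocyclic carbon carries two very different substituents (hydrogen and the bulky ring A aryl group); the remote C2 centre should have little influence, and because C2 is already fixed a minor methine epimer is a diastereomer removable by chromatography. The step needs C- over O-alkylation at a single site of ring D, which the ortho template and the two equivalent free carbons of 10 provide (dioxaborins closed through either flanking oxygen converge on 13). It also needs ring D and not ring A to become quinoid, which the two ring A benzyl ethers ensure, while the hindered C4 aryl ketone should not compete with the aldehyde.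

Step 8
Reactants: 13 (2S)-5,7-bis(benzyloxy)-6-methyl-2-phenyl-8-[(S)-phenyl(2,4,6-trihydroxy-3-methylphenyl)methyl]chroman-4-one
Product: 14 (2S)-5,7-bis(benzyloxy)-8-[(S)-(2,6-dihydroxy-4-methoxy-3-methylphenyl)(phenyl)methyl]-6-methyl-2-phenylchroman-4-one
Conditions: Me3SiCHN2 (1.05 equiv), iPr2NEt, MeCN–MeOH, 0 °C
Reagents that add atoms: (trimethylsilyl)diazomethane, C[Si](C)(C)C=[N+]=[N-]
Why: O-Methylation of a phenol with (trimethylsilyl)diazomethane under conditions too mild to open ring C should go to the ring D 4-hydroxyl (para to the methine, flanked by CH3 and H), the only one of the three not shielded by the triarylmethyl carbon.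

Step 9
Reactants: 14 (2S)-5,7-bis(benzyloxy)-8-[(S)-(2,6-dihydroxy-4-methoxy-3-methylphenyl)(phenyl)methyl]-6-methyl-2-phenylchroman-4-one
Product: 15 (2S)-8-[(S)-(2,6-dihydroxy-4-methoxy-3-methylphenyl)(phenyl)methyl]-5,7-dihydroxy-6-methyl-2-phenylchroman-4-one
Conditions: H2 (1 atm), Pd/C, EtOAc–MeOH, rt
Reagents that add atoms: none
Why: Hydrogenolysis of the two aryl benzyl ethers over Pd/C at ambient pressure should be faster than cleavage of the cyclic benzylic C2–O1 bond or reduction of the aryl ketone, so the 5- and 7-hydroxyls are freed without touching either stereocentre.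

**Compound list**

1 | 5,7-dihydroxy-4H-chromen-4-one | O=c1ccoc2cc(O)cc(O)c12 | starting material
2 | 7-(benzyloxy)-5-hydroxy-4H-chromen-4-one | O=c1ccoc2cc(OCc3ccccc3)cc(O)c12 | intermediate
3 | 7-(benzyloxy)-5-hydroxy-6-iodo-4H-chromen-4-one | O=c1ccoc2cc(OCc3ccccc3)c(I)c(O)c12 | intermediate
4 | 7-(benzyloxy)-5-hydroxy-6-methyl-4H-chromen-4-one | O=c1ccoc2cc(OCc3ccccc3)c(C)c(O)c12 | intermediate
5 | 5,7-bis(benzyloxy)-6-methyl-4H-chromen-4-one | O=c1ccoc2cc(OCc3ccccc3)c(C)c(OCc3ccccc3)c12 | intermediate
6 | phenylboronic acid | OB(O)c1ccccc1 | starting material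
7 | (2S)-5,7-bis(benzyloxy)-6-methyl-2-phenylchroman-4-one | Cc1c(OCc2ccccc2)cc2O[C@H](c3ccccc3)CC(=O)c2c1OCc1ccccc1 | intermediate
8 | (2S)-5,7-bis(benzyloxy)-8-[chloro(methoxy)methyl]-6-methyl-2-phenylchroman-4-one, both epimers at the new carbon, formed and hydrolysed in step 6 | COC(Cl)c1c(OCc2ccccc2)c(C)c(OCc2ccccc2)c2c1O[C@H](c1ccccc1)CC2=O | intermediate
9 | (2S)-5,7-bis(benzyloxy)-6-methyl-4-oxo-2-phenylchromane-8-carbaldehyde | O=Cc1c(OCc2ccccc2)c(C)c(OCc2ccccc2)c2c1O[C@H](c1ccccc1)CC2=O | intermediate
10 | 2-methylbenzene-1,3,5-triol (2-methylphloroglucinol) | Cc1c(O)cc(O)cc1O | starting material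
11 | (2S)-5,7-bis(benzyloxy)-8-(5,7-dihydroxy-6-methyl-2-phenyl-4H-1,3,2-benzodioxaborin-4-yl)-6-methyl-2-phenylchroman-4-one, both epimers at the dioxaborin C4, drawn closed through the less hindered ring D oxygen, formed and consumed in step 7 | Cc1c(O)cc2OB(c3ccccc3)OC(c2c1O)c1c(OCc2ccccc2)c(C)c(OCc2ccccc2)c2c1O[C@H](c1ccccc1)CC2=O | intermediate
12 | ring D ortho-quinone methide bound through its carbonyl oxygen to phenylboron 3,3'-dibromo-1,1'-binaphthalene-2,2'-diolate (ate complex, alkene geometry and biaryl axis not drawn), formed and consumed in step 7 | CC1=C(O)C(=Cc2c(OCc3ccccc3)c(C)c(OCc3ccccc3)c3c2O[C@H](c2ccccc2)CC3=O)C(=[O+][B-]2(c3ccccc3)Oc3c(Br)cc4ccccc4c3-c3c(O2)c(Br)cc4ccccc34)C=C1O | intermediate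
13 | (2S)-5,7-bis(benzyloxy)-6-methyl-2-phenyl-8-[(S)-phenyl(2,4,6-trihydroxy-3-methylphenyl)methyl]chroman-4-one | Oc1cc(O)c([C@H](c2ccccc2)c2c(OCc3ccccc3)c(C)c(OCc3ccccc3)c3c2O[C@H](c2ccccc2)CC3=O)c(O)c1C | intermediate
14 | (2S)-5,7-bis(benzyloxy)-8-[(S)-(2,6-dihydroxy-4-methoxy-3-methylphenyl)(phenyl)methyl]-6-methyl-2-phenylchroman-4-one | COc1cc(O)c([C@H](c2ccccc2)c2c(OCc3ccccc3)c(C)c(OCc3ccccc3)c3c2O[C@H](c2ccccc2)CC3=O)c(O)c1C | intermediate
15 | (2S)-8-[(S)-(2,6-dihydroxy-4-methoxy-3-methylphenyl)(phenyl)methyl]-5,7-dihydroxy-6-methyl-2-phenylchroman-4-one | COc1cc(O)c([C@H](c2ccccc2)c2c(O)c(C)c(O)c3c2O[C@H](c2ccccc2)CC3=O)c(O)c1C | target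

**Step count**

Total steps: 9. Longest linear sequence: 9 steps (1 → 2 → 3 → 4 → 5 → 7 → 9 → 13 → 14 → 15); 6 and 10 enter as purchased components.

**Steps most likely to fail**

Step 7 (proposed new method). Phenyl may migrate from boron before the biphenol is bound, which would erode facial selectivity at the methine. Migration of an unactivated phenyl group may also be slower than capture of the stabilised quinone methide by a second molecule of 10 or than its oligomerisation. The fallback uses known chemistry, sets out from 9 and returns at 13. Chemoselective addition of PhTi(OiPr)3 (THF, −40 °C) to the aldehyde in the presence of the hindered aryl ketone should give (2S)-5,7-bis(benzyloxy)-8-[hydroxy(phenyl)methyl]-6-methyl-2-phenylchroman-4-one F1 as a mixture of carbinol epimers. Brønsted acid-catalysed Friedel–Crafts alkylation of excess 10 (diphenyl phosphate, MeCN, 0 °C) through the diarylmethyl cation stabilised by the three oxygens of ring A should then give 13 together with its methine epimer (2S)-5,7-bis(benzyloxy)-6-methyl-2-phenyl-8-[(R)-phenyl(2,4,6-trihydroxy-3-methylphenyl)methyl]chroman-4-one F2. Because C2 is fixed, the two are diastereomers and would be separated by chromatography. This gives up catalyst control at the methine in exchange for two well-known bond formations.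

Step 8. The small methylating agent may discriminate poorly between the three ring D phenols, or methylation may run on to di- and tri-ethers. The fallback sets out from 13 and returns at 15.
- A bulky silyl chloride (TBDPSCl, imidazole, DMF, 0 °C), far more sensitive to the triarylmethyl neighbour, should silylate only the 4-hydroxyl to give (2S)-5,7-bis(benzyloxy)-8-[(S)-{4-[(tert-butyldiphenylsilyl)oxy]-2,6-dihydroxy-3-methylphenyl}(phenyl)methyl]-6-methyl-2-phenylchroman-4-one F3.
- The two hindered hydroxyls are then capped as benzyl carbonates (CbzCl, pyridine, DMAP) to give (2S)-5,7-bis(benzyloxy)-8-[(S)-{2,6-bis[(benzyloxycarbonyl)oxy]-4-[(tert-butyldiphenylsilyl)oxy]-3-methylphenyl}(phenyl)methyl]-6-methyl-2-phenylchroman-4-one F4.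
- The silyl ether is cleaved (HF·pyridine, THF) to give (2S)-5,7-bis(benzyloxy)-8-[(S)-{2,6-bis[(benzyloxycarbonyl)oxy]-4-hydroxy-3-methylphenyl}(phenyl)methyl]-6-methyl-2-phenylchroman-4-one F5.
- The single free phenol is methylated (Me3SiCHN2, iPr2NEt, MeCN–MeOH) to give (2S)-5,7-bis(benzyloxy)-8-[(S)-{2,6-bis[(benzyloxycarbonyl)oxy]-4-methoxy-3-methylphenyl}(phenyl)methyl]-6-methyl-2-phenylchroman-4-one F6.
- Hydrogenolysis under the conditions of step 9 should remove both carbonates and both benzyl ethers at once and deliver 15.

Step 6. The acid set free during formylation may remove the peri 5-benzyl ether or open ring C by enolisation and loss of the phenoxide, which would erode the C2 configuration. The two oxygen substituents flanking C8 may also slow the attack. The fallback sets out from 5 and returns at 9, and moves the formylation in front of the stereocentre. Vilsmeier–Haack formylation of chromone 5 (POCl3, DMF, 0 → 60 °C; aq. NaOAc), which has no enolisable CH2 and no stereocentre, should give 5,7-bis(benzyloxy)-6-methyl-4-oxo-4H-chromene-8-carbaldehyde F7. The rhodium-catalysed asymmetric 1,4-addition of 6 under the conditions of step 5 should then give 9 directly, since the hindered electron-rich aldehyde is a poor acceptor for 1,2-arylation under these base-free conditions.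

**Further compounds**

F1 | step 7 | (2S)-5,7-bis(benzyloxy)-8-[hydroxy(phenyl)methyl]-6-methyl-2-phenylchroman-4-one (carbinol epimers) | OC(c1ccccc1)c1c(OCc2ccccc2)c(C)c(OCc2ccccc2)c2c1O[C@H](c1ccccc1)CC2=O
F2 | step 7 | (2S)-5,7-bis(benzyloxy)-6-methyl-2-phenyl-8-[(R)-phenyl(2,4,6-trihydroxy-3-methylphenyl)methyl]chroman-4-one | Oc1cc(O)c([C@@H](c2ccccc2)c2c(OCc3ccccc3)c(C)c(OCc3ccccc3)c3c2O[C@H](c2ccccc2)CC3=O)c(O)c1C
F3 | step 8 | (2S)-5,7-bis(benzyloxy)-8-[(S)-{4-[(tert-butyldiphenylsilyl)oxy]-2,6-dihydroxy-3-methylphenyl}(phenyl)methyl]-6-methyl-2-phenylchroman-4-one | CC(C)(C)[Si](Oc1cc(O)c([C@H](c2ccccc2)c2c(OCc3ccccc3)c(C)c(OCc3ccccc3)c3c2O[C@H](c2ccccc2)CC3=O)c(O)c1C)(c1ccccc1)c1ccccc1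
F4 | step 8 | (2S)-5,7-bis(benzyloxy)-8-[(S)-{2,6-bis[(benzyloxycarbonyl)oxy]-4-[(tert-butyldiphenylsilyl)oxy]-3-methylphenyl}(phenyl)methyl]-6-methyl-2-phenylchroman-4-one | CC(C)(C)[Si](Oc1cc(OC(=O)OCc2ccccc2)c([C@H](c2ccccc2)c2c(OCc3ccccc3)c(C)c(OCc3ccccc3)c3c2O[C@H](c2ccccc2)CC3=O)c(OC(=O)OCc2ccccc2)c1C)(c1ccccc1)c1ccccc1
F5 | step 8 | (2S)-5,7-bis(benzyloxy)-8-[(S)-{2,6-bis[(benzyloxycarbonyl)oxy]-4-hydroxy-3-methylphenyl}(phenyl)methyl]-6-methyl-2-phenylchroman-4-one | Oc1cc(OC(=O)OCc2ccccc2)c([C@H](c2ccccc2)c2c(OCc3ccccc3)c(C)c(OCc3ccccc3)c3c2O[C@H](c2ccccc2)CC3=O)c(OC(=O)OCc2ccccc2)c1C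
F6 | step 8 | (2S)-5,7-bis(benzyloxy)-8-[(S)-{2,6-bis[(benzyloxycarbonyl)oxy]-4-methoxy-3-methylphenyl}(phenyl)methyl]-6-methyl-2-phenylchroman-4-one | COc1cc(OC(=O)OCc2ccccc2)c([C@H](c2ccccc2)c2c(OCc3ccccc3)c(C)c(OCc3ccccc3)c3c2O[C@H](c2ccccc2)CC3=O)c(OC(=O)OCc2ccccc2)c1C
F7 | step 6 | 5,7-bis(benzyloxy)-6-methyl-4-oxo-4H-chromene-8-carbaldehyde | O=Cc1c(OCc2ccccc2)c(C)c(OCc2ccccc2)c2c(=O)ccoc12
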